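## Retrosynthetic overview

1. Numbering: C1 angular-methyl fusion carbon; C2, C3 ring CH2; C4 isopropyl carbinol carbon; C5 fusion CH; C6 CHOH; C7=C8(CH3); C9 ketone; C10 CH2. The target is the C4 4-hydroxybenzoate of a trans-fused five/seven bicycle.
2. Feature used: with the C8 methyl left off and C6 at the ketone level, the seven-membered ring C1–C5–C6(=O)–C7=C8–C9(=O)–C10 has a mirror plane through C1 and the midpoint of C7=C8. The C5 and C10 methylenes are therefore enantiotopic.
3. Key disconnection: C4–C5, which opens the five-membered ring C1–C2–C3–C4–C5 to an achiral 6,6-disubstituted cyclohept-2-ene-1,4-dione carrying the isopropyl ketone side chain. A chiral lithium amide enolises at C5 and the aldol closure fixes C1, C4 and C5 together.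
4. After the key step: C4-hydroxyl-directed reduction of C6=O, C8 methyl by α-iodination and Stille coupling, C4 ester last. Before it: the ene-dione by one-carbon ring expansion (siloxycyclopropane, FeCl3) of a 5,5-disubstituted cyclohexane-1,3-dione, itself from malonate annulation of an enone made from geranic acid.
5. Ring order: six-membered dione, then seven-membered ene-dione, then the five-membered ring in the key step.

Key step: step 8

The enantiomer of the amide is chosen so that it removes the C5 proton leading to the (1R) series drawn.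

## Route

Step 1
Reactants: 1 geranic acid, (2E)-3,7-dimethylocta-2,6-dienoic acid (an E/Z mixture serves equally)
Product: 2 (3E)-4,8-dimethylnona-3,7-dien-2-one
Conditions: MeLi (2.2 equiv), Et2O, 0 °C to rt; inverse quench into cold 1 M HCl
Reagents that add atoms: methyllithium, C[Li]
Why: Organolithium ketone synthesis from a carboxylic acid: MeLi adds to the lithium carboxylate to give a geminal dialkoxide that is stable until work-up, so the methyl ketone is released only on quenching and over-addition is limited.

Step 2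
Reactants: 2 (3E)-4,8-dimethylnona-3,7-dien-2-one
Product: 3 (3E)-6-(3,3-dimethyloxiran-2-yl)-4-methylhex-3-en-2-one (racemic)
Conditions: mCPBA (1.05 equiv), NaHCO3, CH2Cl2, 0 °C
Reagents that add atoms: 3-chloroperoxybenzoic acid, OOC(=O)c1cccc(Cl)c1
Why: Prilezhaev epoxidation, chemoselective for the electron-rich trisubstituted terminal alkene because the conjugated C3=C4 bond is deactivated by the carbonyl; the epoxide stereocentre is destroyed in step 3.

Step 3
Reactants: 3 (3E)-6-(3,3-dimethyloxiran-2-yl)-4-methylhex-3-en-2-one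
Product: 4 (3E)-4,8-dimethylnon-3-ene-2,7-dione
Conditions: BF3·OEt2 (0.2 equiv), CH2Cl2, −30 to 0 °C
Reagents that add atoms: none
Why: Meinwald rearrangement: the Lewis acid opens the epoxide at its tertiary carbon and a 1,2-hydride shift from the neighbouring CH gives the isopropyl ketone, the enone being inert under these conditions.

Step 4
Reactants: 4 (3E)-4,8-dimethylnon-3-ene-2,7-dione; 5 diethyl malonate
Product: 8 5-methyl-5-(4-methyl-3-oxopentyl)cyclohexane-1,3-dione, via cyclised keto ester 6 (not isolated), via dione carboxylic acid 7 (not isolated)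
Conditions: NaOEt, EtOH, reflux; then aq. KOH, reflux; then HCl to pH 1, 70 °C
Reagents that add atoms: none
Why: Michael addition of malonate to the β,β-disubstituted enone (creating the quaternary carbon), intramolecular Claisen condensation, saponification and decarboxylation, i.e. the classical dimedone synthesis applied to a mesityl oxide homologue; the stabilised 1,3-dione enolate is the thermodynamic sink and the side-chain ketone is a spectator.

Step 5
Reactants: 8 5-methyl-5-(4-methyl-3-oxopentyl)cyclohexane-1,3-dione
Product: 9 5-methyl-5-(4-methyl-3-oxopentyl)-3-[(trimethylsilyl)oxy]cyclohex-2-en-1-one (racemic)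
Conditions: Me3SiCl, Et3N, THF, 0 °C to rt; used crude
Reagents that add atoms: chlorotrimethylsilane, C[Si](C)(C)Cl
Why: O-Silylation of the acidic, enolised 1,3-dione (a vinylogous acid) with a silyl chloride and amine base; the simple dialkyl ketone is not enolised under these conditions.

Step 6
Reactants: 9 5-methyl-5-(4-methyl-3-oxopentyl)-3-[(trimethylsilyl)oxy]cyclohex-2-en-1-one
Product: 10 4-methyl-4-(4-methyl-3-oxopentyl)-6-[(trimethylsilyl)oxy]bicyclo[4.1.0]heptan-2-one (racemic diastereomer mixture)
Conditions: Et2Zn, CH2I2, CH2Cl2, 0 °C to rt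
Reagents that add atoms: diiodomethane, ICI
Why: Simmons–Smith cyclopropanation (Furukawa reagent) of the silyl enol ether double bond, the only alkene present, as known for silyl enol ethers of 1,3-diketones; the diastereomer mixture is inconsequential because both cyclopropane stereocentres are lost in step 7.

Step 7
Reactants: 10 4-methyl-4-(4-methyl-3-oxopentyl)-6-[(trimethylsilyl)oxy]bicyclo[4.1.0]heptan-2-one
Product: 12 6-methyl-6-(4-methyl-3-oxopentyl)cyclohept-2-ene-1,4-dione, via chloro dione 11 (not isolated)
Conditions: FeCl3 (2.2 equiv), DMF, 0 °C to rt; then Et3N, CH2Cl2, 0 °C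
Reagents that add atoms: none
Why: FeCl3-mediated oxidative ring expansion of a siloxycyclopropane: one-electron oxidation and β-scission of the internal cyclopropane bond give the ring-enlarged radical (here also α to the old ketone), chlorine transfer gives chloro dione 11, and amine-induced E1cB loss of HCl from between the two carbonyls gives the achiral ene-dione.

Step 8
Reactants: 12 6-methyl-6-(4-methyl-3-oxopentyl)cyclohept-2-ene-1,4-dione
Product: 15 (3R,3aR,8aR)-3-hydroxy-8a-methyl-3-(propan-2-yl)-2,3,3a,8a-tetrahydroazulene-4,7(1H,8H)-dione, via ring lithium enolate 13 (not isolated), via lithium aldolate 14 (not isolated)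
Conditions: C2-symmetric bis(1-phenylethyl)amine hydrochloride (1.1 equiv, of the appropriate hand to give 15), n-BuLi (2.2 equiv), THF, −78 to 0 to −100 °C (amide plus 1 equiv LiCl); slow addition of 12; −78 °C, then −40 °C; AcOH in THF at −78 °C; product used at once in step 9
Reagents that add atoms: none
Why: Proposed new method: the LiCl-containing chiral lithium amide should bind the C6 carbonyl and remove the π-aligned proton of one of the two enantiotopic α-methylenes (C5, not C10), and the cross-conjugated lithium enolate 13 should add to the side-chain ketone through a six-membered O–Li–O chelate to give aldolate 14; the closest known reaction types are enantioselective deprotonations of prochiral cyclic ketones with this class of base and desymmetrising intramolecular aldol reactions of prochiral diketones. The five-membered ring C1–C2–C3–C4–C5 is closed in a 5-(enolexo)-exo-trig mode, the enolate C5=C6 bond lying outside the new ring. C1 becomes stereogenic through the base's choice between C5 and C10; C4 is set by the chelate, which holds the ketone oxygen syn to the enolate oxygen (C4–O cis to C6, isopropyl next to H5); C5 is set by the ring fusion. Because the kinetically easier closure from an axial side chain should give the cis-fused chelate, whose C1/C4 relationship is wrong and cannot be mended by epimerising C5 alone, the aldolate is held at −40 °C so that it can reopen and reclose by retro-aldol within the same C1-defined enolate until the trans-fused chelate is reached, which is expected to be the more stable ring fusion with the C4 branch equatorial and coplanar with the C6 carbonyl, and it is then quenched cold. The step needs deprotonation of the ring in preference to the side-chain ketone, which the greater acidity of an α-CH2 next to the electron-poor ene-dione carbonyl should provide, and it needs the absence of proton transfer between enolate and ketone sites, which would pass through achiral 12 and erode the enantiomeric excess; a slight excess of base, aprotic medium and low temperature serve this.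

Step 9
Reactants: 15 (3R,3aR,8aR)-3-hydroxy-8a-methyl-3-(propan-2-yl)-2,3,3a,8a-tetrahydroazulene-4,7(1H,8H)-dione
Product: 16 (1R,3aR,8S,8aS)-1,8-dihydroxy-3a-methyl-1-(propan-2-yl)-2,3,3a,4,8,8a-hexahydroazulen-5(1H)-one
Conditions: Me4NBH(OAc)3, MeCN/AcOH (1:1), −40 to −20 °C
Reagents that add atoms: none
Why: Evans–Saksena directed reduction: the C4 hydroxyl exchanges onto boron and hydride is delivered intramolecularly through a chair-like six-membered transition state to the C6 carbonyl, which should give the 1,3-anti diol (6S, new H cis to the C4 branch on the seven-membered ring), while the C9 ketone, which has no directing hydroxyl, is not reduced by this mild hydride.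

Step 10
Reactants: 16 (1R,3aR,8S,8aS)-1,8-dihydroxy-3a-methyl-1-(propan-2-yl)-2,3,3a,4,8,8a-hexahydroazulen-5(1H)-one
Product: 17 (1R,3aR,8S,8aS)-8-[(tert-butyldimethylsilyl)oxy]-1-hydroxy-3a-methyl-1-(propan-2-yl)-2,3,3a,4,8,8a-hexahydroazulen-5(1H)-one
Conditions: TBSCl, imidazole, DMF, rt
Reagents that add atoms: tert-butyldimethylsilyl chloride, CC(C)(C)[Si](C)(C)Cl
Why: Silyl ether formation, selective for the secondary allylic C6 hydroxyl because the tertiary C4 hydroxyl is too hindered for TBSCl/imidazole.

Step 11
Reactants: 17 (1R,3aR,8S,8aS)-8-[(tert-butyldimethylsilyl)oxy]-1-hydroxy-3a-methyl-1-(propan-2-yl)-2,3,3a,4,8,8a-hexahydroazulen-5(1H)-one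
Product: 18 (1R,3aR,8R,8aS)-8-[(tert-butyldimethylsilyl)oxy]-1-hydroxy-6-iodo-3a-methyl-1-(propan-2-yl)-2,3,3a,4,8,8a-hexahydroazulen-5(1H)-one (same geometry; the descriptor at C8 changes because iodine raises the priority of the alkene branch)
Conditions: I2, pyridine, CH2Cl2, 0 °C to rt
Reagents that add atoms: iodine, II
Why: α-Iodination of an enone with iodine and pyridine (conjugate addition of pyridine at C7, iodination of the enolate at C8, elimination), which can only occur at C8 because C9 is now the sole enone carbonyl.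

Step 12
Reactants: 18 (1R,3aR,8R,8aS)-8-[(tert-butyldimethylsilyl)oxy]-1-hydroxy-6-iodo-3a-methyl-1-(propan-2-yl)-2,3,3a,4,8,8a-hexahydroazulen-5(1H)-one
Product: 19 (1R,3aR,8S,8aS)-8-[(tert-butyldimethylsilyl)oxy]-1-hydroxy-3a,6-dimethyl-1-(propan-2-yl)-2,3,3a,4,8,8a-hexahydroazulen-5(1H)-one
Conditions: Me4Sn, Pd(PPh3)4 (5 mol%), CuI (10 mol%), DMF, 60 °C
Reagents that add atoms: tetramethylstannane, C[Sn](C)(C)C
Why: Stille cross-coupling of the α-iodoenone with tetramethyltin, CuI accelerating transmetalation; the free tertiary hydroxyl, the silyl ether and the enone are tolerated.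

Step 13
Reactants: 20 4-hydroxybenzoic acid
Product: 21 tert-butyldimethylsilyl 4-[(tert-butyldimethylsilyl)oxy]benzoate
Conditions: TBSCl (2.2 equiv), imidazole, DMF, rt
Reagents that add atoms: tert-butyldimethylsilyl chloride, CC(C)(C)[Si](C)(C)Cl
Why: Silylation of both the phenol and the carboxylic acid with TBSCl/imidazole.

Step 14
Reactants: 21 tert-butyldimethylsilyl 4-[(tert-butyldimethylsilyl)oxy]benzoate
Product: 22 4-[(tert-butyldimethylsilyl)oxy]benzoyl chloride
Conditions: (COCl)2, DMF (cat.), CH2Cl2, 0 °C to rt; used crude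
Reagents that add atoms: oxalyl chloride, ClC(=O)C(Cl)=O
Why: Conversion of a silyl ester into the acid chloride with oxalyl chloride and catalytic DMF (Vilsmeier-type activation) under neutral conditions that leave the aryl silyl ether intact.

Step 15
Reactants: 19 (1R,3aR,8S,8aS)-8-[(tert-butyldimethylsilyl)oxy]-1-hydroxy-3a,6-dimethyl-1-(propan-2-yl)-2,3,3a,4,8,8a-hexahydroazulen-5(1H)-one; 22 4-[(tert-butyldimethylsilyl)oxy]benzoyl chloride
Product: 24 (1R,3aR,8S,8aS)-8-[(tert-butyldimethylsilyl)oxy]-3a,6-dimethyl-5-oxo-1-(propan-2-yl)-1,2,3,3a,4,5,8,8a-octahydroazulen-1-yl 4-[(tert-butyldimethylsilyl)oxy]benzoate, via lithium alkoxide 23 (not isolated)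
Conditions: LiN(SiMe3)2 (1.05 equiv), THF, −78 °C; then 22, −78 to 0 °C
Reagents that add atoms: none
Why: Acylation of a hindered tertiary alcohol through its lithium alkoxide (nucleophilic acyl substitution on the acid chloride); O–H deprotonation by the silylamide at −78 °C is much faster than enolisation at C10, and no stereocentre is touched.

Step 16
Reactants: 24 (1R,3aR,8S,8aS)-8-[(tert-butyldimethylsilyl)oxy]-3a,6-dimethyl-5-oxo-1-(propan-2-yl)-1,2,3,3a,4,5,8,8a-octahydroazulen-1-yl 4-[(tert-butyldimethylsilyl)oxy]benzoate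
Product: 25 (1R,3aR,8S,8aS)-8-hydroxy-3a,6-dimethyl-5-oxo-1-(propan-2-yl)-1,2,3,3a,4,5,8,8a-octahydroazulen-1-yl 4-hydroxybenzoate (CNP0153637.1)
Conditions: HF·pyridine, pyridine, THF, 0 °C to rt
Reagents that add atoms: none
Why: Fluoride-mediated cleavage of both the aryl and the secondary silyl ether; the buffered, mildly acidic medium should leave the tertiary ester in place and avoid base-induced acyl migration to the freed C6 hydroxyl.

## Compound list

1 | geranic acid, (2E)-3,7-dimethylocta-2,6-dienoic acid | CC(C)=CCC/C(C)=C/C(O)=O | starting material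
2 | (3E)-4,8-dimethylnona-3,7-dien-2-one | CC(C)=CCC/C(C)=C/C(C)=O | intermediate
3 | (3E)-6-(3,3-dimethyloxiran-2-yl)-4-methylhex-3-en-2-one, racemic | CC1(C)OC1CC/C(C)=C/C(C)=O | intermediate
4 | (3E)-4,8-dimethylnon-3-ene-2,7-dione | CC(C)C(=O)CC/C(C)=C/C(C)=O | intermediate
5 | diethyl malonate | CCOC(=O)CC(=O)OCC | starting material
6 | ethyl 6-methyl-6-(4-methyl-3-oxopentyl)-2,4-dioxocyclohexane-1-carboxylate, stereoisomer mixture, present as its enolate, not isolated | CCOC(=O)C1C(=O)CC(=O)CC1(C)CCC(=O)C(C)C | intermediate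
7 | 6-methyl-6-(4-methyl-3-oxopentyl)-2,4-dioxocyclohexane-1-carboxylic acid, not isolated | OC(=O)C1C(=O)CC(=O)CC1(C)CCC(=O)C(C)C | intermediate
8 | 5-methyl-5-(4-methyl-3-oxopentyl)cyclohexane-1,3-dione | CC(C)C(=O)CCC1(C)CC(=O)CC(=O)C1 | intermediate
9 | 5-methyl-5-(4-methyl-3-oxopentyl)-3-[(trimethylsilyl)oxy]cyclohex-2-en-1-one, racemic | CC(C)C(=O)CCC1(C)CC(=O)C=C(O[Si](C)(C)C)C1 | intermediate
10 | 4-methyl-4-(4-methyl-3-oxopentyl)-6-[(trimethylsilyl)oxy]bicyclo[4.1.0]heptan-2-one, racemic diastereomer mixture | CC(C)C(=O)CCC1(C)CC(=O)C2CC2(O[Si](C)(C)C)C1 | intermediate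
11 | 2-chloro-6-methyl-6-(4-methyl-3-oxopentyl)cycloheptane-1,4-dione, stereoisomer mixture, not isolated | CC(C)C(=O)CCC1(C)CC(=O)CC(Cl)C(=O)C1 | intermediate
12 | 6-methyl-6-(4-methyl-3-oxopentyl)cyclohept-2-ene-1,4-dione, achiral key-step precursor | CC(C)C(=O)CCC1(C)CC(=O)C=CC(=O)C1 | intermediate
13 | lithium (3R)-3-methyl-3-(4-methyl-3-oxopentyl)-5-oxocyclohepta-1,6-dien-1-olate, not isolated | CC(C)C(=O)CC[C@]1(C)CC(=O)C=CC(O[Li])=C1 | intermediate
14 | lithium (3R,3aR,8aR)-8a-methyl-4,7-dioxo-3-(propan-2-yl)-1,2,3,3a,4,7,8,8a-octahydroazulen-3-olate, not isolated | O=C1C=CC(=O)[C@@H]2[C@](C)(CC[C@@]2(O[Li])C(C)C)C1 | intermediate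
15 | (3R,3aR,8aR)-3-hydroxy-8a-methyl-3-(propan-2-yl)-2,3,3a,8a-tetrahydroazulene-4,7(1H,8H)-dione, key-step product | O=C1C=CC(=O)[C@@H]2[C@](C)(CC[C@@]2(O)C(C)C)C1 | intermediate
16 | (1R,3aR,8S,8aS)-1,8-dihydroxy-3a-methyl-1-(propan-2-yl)-2,3,3a,4,8,8a-hexahydroazulen-5(1H)-one | O=C1C=C[C@H](O)[C@@H]2[C@](C)(CC[C@@]2(O)C(C)C)C1 | intermediate
17 | (1R,3aR,8S,8aS)-8-[(tert-butyldimethylsilyl)oxy]-1-hydroxy-3a-methyl-1-(propan-2-yl)-2,3,3a,4,8,8a-hexahydroazulen-5(1H)-one | O=C1C=C[C@H](O[Si](C)(C)C(C)(C)C)[C@@H]2[C@](C)(CC[C@@]2(O)C(C)C)C1 | intermediate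
18 | (1R,3aR,8R,8aS)-8-[(tert-butyldimethylsilyl)oxy]-1-hydroxy-6-iodo-3a-methyl-1-(propan-2-yl)-2,3,3a,4,8,8a-hexahydroazulen-5(1H)-one | O=C1C(I)=C[C@H](O[Si](C)(C)C(C)(C)C)[C@@H]2[C@](C)(CC[C@@]2(O)C(C)C)C1 | intermediate
19 | (1R,3aR,8S,8aS)-8-[(tert-butyldimethylsilyl)oxy]-1-hydroxy-3a,6-dimethyl-1-(propan-2-yl)-2,3,3a,4,8,8a-hexahydroazulen-5(1H)-one | CC1=C[C@H](O[Si](C)(C)C(C)(C)C)[C@@H]2[C@](C)(CC[C@@]2(O)C(C)C)CC1=O | intermediate
20 | 4-hydroxybenzoic acid | OC(=O)c1ccc(O)cc1 | starting material
21 | tert-butyldimethylsilyl 4-[(tert-butyldimethylsilyl)oxy]benzoate | CC(C)(C)[Si](C)(C)OC(=O)c1ccc(O[Si](C)(C)C(C)(C)C)cc1 | intermediate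
22 | 4-[(tert-butyldimethylsilyl)oxy]benzoyl chloride | ClC(=O)c1ccc(O[Si](C)(C)C(C)(C)C)cc1 | intermediate
23 | lithium alkoxide of 19 at C4–O, not isolated | CC1=C[C@H](O[Si](C)(C)C(C)(C)C)[C@@H]2[C@](C)(CC[C@@]2(O[Li])C(C)C)CC1=O | intermediate
24 | (1R,3aR,8S,8aS)-8-[(tert-butyldimethylsilyl)oxy]-3a,6-dimethyl-5-oxo-1-(propan-2-yl)-1,2,3,3a,4,5,8,8a-octahydroazulen-1-yl 4-[(tert-butyldimethylsilyl)oxy]benzoate | CC1=C[C@H](O[Si](C)(C)C(C)(C)C)[C@@H]2[C@](C)(CC[C@@]2(OC(=O)c2ccc(O[Si](C)(C)C(C)(C)C)cc2)C(C)C)CC1=O | intermediate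
25 | (1R,3aR,8S,8aS)-8-hydroxy-3a,6-dimethyl-5-oxo-1-(propan-2-yl)-1,2,3,3a,4,5,8,8a-octahydroazulen-1-yl 4-hydroxybenzoate | CC1=C[C@H](O)[C@@H]2[C@](C)(CC[C@@]2(OC(=O)c2ccc(O)cc2)C(C)C)CC1=O | target

## Step count and risks

Total step count: 16.
Longest linear sequence: 14 steps (steps 1 to 12, 15 and 16); steps 13 and 14 are a two-step side branch.

Steps most likely to fail:

1. Step 8 (bears the new-method label). What may go wrong:
   - competing enolisation of the side-chain ketone;
   - electron transfer from, or conjugate addition of, the amide to the ene-dione;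
   - closure that stops at the cis-fused aldolate instead of re-equilibrating;
   - proton transfer through achiral 12 that erodes the enantiomeric excess.

   Fallback (known chemistry): starting from 12, the same closure is run with achiral LiN(iPr)2 (THF, −78 to −40 °C), where the aldolate can be equilibrated freely because no enantiomeric excess is at stake, to give the racemic ketol F1. This is reduced as in step 9 to the racemic diol F2, diastereomers being removed by chromatography if needed. The enantiomers of F2 are separated by preparative chromatography on a chiral stationary phase, and the (1R,3aR,8S,8aS) enantiomer is 16, where the route is rejoined.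

2. Step 7. What may go wrong:
   - ionic, Lewis-acid opening of the donor–acceptor cyclopropane competing with the oxidative pathway, so that chlorine is not installed and the saturated dione results;
   - loss of the reactive ene-dione by conjugate addition during work-up.

   Fallback: from 10, the cyclopropane is opened on purpose by the ionic route (dilute HCl, THF/H2O, rt) to the saturated trione 6-methyl-6-(4-methyl-3-oxopentyl)cycloheptane-1,4-dione F3. The CH2–CH2 unit between the two ring carbonyls is then dehydrogenated with SeO2 (dioxane, reflux), a known conversion of 1,4-diketones into ene-diones, and the route is rejoined at 12.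

3. Step 15. What may go wrong:
   - slow acylation of the hindered tertiary alkoxide;
   - competing enolisation at C10 followed by C- or O-acylation of the enone;
   - silyl migration from O6 to the C4 alkoxide.

   Fallback: silyl ester 21 and acid chloride 22 are combined (CH2Cl2, rt) to the symmetric 4-[(tert-butyldimethylsilyl)oxy]benzoic anhydride F4. Alcohol 19 is then acylated with this anhydride under Sc(OTf)3 catalysis (MeCN, −20 °C), so the acyl donor is activated by a Lewis acid and no base is present; the route is rejoined at 24.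

## Further compounds

F1 | step 8 | racemic (3R*,3aR*,8aR*)-3-hydroxy-8a-methyl-3-(propan-2-yl)-2,3,3a,8a-tetrahydroazulene-4,7(1H,8H)-dione | O=C1C=CC(=O)[C@@H]2[C@](C)(CC[C@@]2(O)C(C)C)C1.O=C1C=CC(=O)[C@H]2[C@@](C)(CC[C@]2(O)C(C)C)C1
F2 | step 8 | racemic (1R*,3aR*,8S*,8aS*)-1,8-dihydroxy-3a-methyl-1-(propan-2-yl)-2,3,3a,4,8,8a-hexahydroazulen-5(1H)-one | O=C1C=C[C@H](O)[C@@H]2[C@](C)(CC[C@@]2(O)C(C)C)C1.O=C1C=C[C@@H](O)[C@H]2[C@@](C)(CC[C@]2(O)C(C)C)C1
F3 | step 7 | 6-methyl-6-(4-methyl-3-oxopentyl)cycloheptane-1,4-dione | CC(C)C(=O)CCC1(C)CC(=O)CCC(=O)C1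
F4 | step 15 | 4-[(tert-butyldimethylsilyl)oxy]benzoic anhydride | CC(C)(C)[Si](C)(C)Oc1ccc(cc1)C(=O)OC(=O)c1ccc(O[Si](C)(C)C(C)(C)C)cc1
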